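## The problem

Atom labels: coumarin numbering (O1, C2 to C8a; ring A is the benzene ring, ring B the pyranone). The side chain on C8 is C1' (stereocentre), C2' (C=O), C3' (bears CH3) and C4' (=CH2).

The target is 6,7-dimethoxycoumarin with a five-carbon chain at C8, C1'H(O-3-methylbutanoyl)–C2'(=O)–C3'(CH3)=C4'H2, and C1' is (R). C8 is the most crowded carbon of ring A, between O1 and the 7-methoxy group, and 6,7-dimethoxycoumarin has no handle that directs a carbon electrophile there. The single stereocentre has no neighbour to control it, so it must come from a catalyst. It is benzylic to an electron-rich ring, α to a ketone and O-acylated, so base removes it by enolisation and acid by ionisation. The isopropenyl ketone is a polymerisable Michael acceptor, the ester and the lactone of ring B do not survive hydroxide or excess organometallics, and the free acyloin would scramble through its enediol. A sound route therefore sets C1' while it is still a plain carbinol, esterifies it, and lets the C2' carbonyl and the C3'=C4' bond appear last under near-neutral conditions. The feature that allows this is the array C2'(=O)–C3'(CH3)=C4'H2 next to a C1' that bears one hydrogen. It is the pattern that an ene-type oxygenation with allylic shift leaves on a C2'H=C3'(CH3)2 (prenyl-type) group, which is how such side chains are presumed to arise in prenylcoumarin biosynthesis.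

## Retrosynthesis

**12 ⇒ 9 (through 10 and 11).** The C2'=O bond and the C3'=C4' π bond are removed together and replaced by the C2'=C3' double bond of a 2-methylprop-1-enyl group. The neighbouring cuts are worse: oxidising a C2' carbinol needs a differentiated diol, acylating C1' last needs the labile acyloin, and forming C2'–C3' from an isopropenyl metal puts an organometallic next to the ester. Ester 9 has no ketone, no Michael acceptor and a stereocentre that cannot enolise. The forward reaction must put oxygen on C2' only, take hydrogen from a methyl group only, and leave C1' alone.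

**9 ⇒ 7 + 8.** The acyl C–O1' bond is cut. Acylation is placed here because C1' of 7 is an ordinary secondary carbinol and the C1'–O bond is not touched. The precursor is the alcohol plus commercial anhydride 8. The forward reaction must stay basic, since the benzylic and allylic C1'–O bond would ionise in acid.

**7 ⇒ 3 + 4 (through 5 and 6).** The C1'–C2' bond is cut. The alternative C8–C1' cut would need an aryl metal with two ortho substituents to add to an enal, for which enantiocontrol is poorly developed. The chosen cut makes C1' the prochiral carbon of aldehyde 3, where catalytic face selection is well established. The chiral C16 alcohol becomes an achiral aldehyde and a C4 bromide. The forward reaction must deliver the alkenyl group to the Si face.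

**3 ⇒ 2 ⇒ 1.** The O7–CH3 bond and then the C8–CHO bond are cut. Scopoletin 1 has a free 7-OH whose only open ortho or para position is C8, so the phenol places the carbon where the dimethyl ether could not. Both precursors are simpler by one carbon. The forward formylation must stay out of ring B.

## Roads not taken

**Alternative 1:** The most obvious cut is the ester C–O bond, made last: 12 from acyloin A1 and 3-methylbutanoyl chloride. A1 would come from ketone A2 through its (Z)-silyl dienol ether A3 by Sharpless asymmetric dihydroxylation (K2OsO2(OH)4, K3Fe(CN)6, phthalazine-linked cinchona ligand), which is the forward key step. The chosen plan is better for three reasons: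
- A1 is an aryl acyloin next to an enone. Through its enediol it can racemise, transpose to the aryl ketone isomer and tautomerise irreversibly to a saturated 1,2-diketone, and its acylation needs base.
- Osmium must choose between the enol ether and the isopropenyl double bond of A3.
- A2 needs several steps of its own from 1, so the enone is carried through more operations.

**Alternative 2:** The C1'–O bond is made by a 1,2-acyloxy shift. Ketone A2 gives (Z)-enol 3-methylbutanoate A4, Shi epoxidation (fructose-derived ketone, KHSO5) gives enol ester epoxide A5, and thermal or mild Lewis-acid rearrangement moves the acyloxy group from C2' to C1' while C2' becomes the ketone. The ester is delivered within the molecule, which is attractive. The chosen plan is better for three reasons: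
- The C1'–O bond of A5 is benzylic to the 2,6-dioxygenated ring A and should open by an SN1 path, which mixes the retention and inversion channels.
- The dioxirane must discriminate three alkenes.
- The route still needs A2.

**Alternative 3:** The C1'–O bond and the stereocentre are made by carbene O–H insertion: α-diazoketone A6 and 3-methylbutanoic acid with Rh2(OAc)4 and a chiral guanidine, through enantioselective proton transfer to the enol. This would be a convergent last step. The chosen plan is better for three reasons:
- A6 requires Regitz diazo transfer onto A2 with an amidine base in the presence of the polymerisable isopropenyl ketone.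
- A6 holds a diazo dipole and an enone dipolarophile in one molecule.
- Enantioselective protonation next to an aryl group with two ortho substituents is not secured by the substrate, and the route is longer.

Key step: step 5

Remark on the chemistry: C1' of the target is (R) (O > C2' > C8 > H); the same spatial arrangement is named (S) in 7 and 9 because C8 outranks the alkenyl carbon; the facial sense of the (−)-MIB catalyst is assumed to be the one it shows with simple aryl aldehydes.

## Steps

Step 1
Reactants: 1 scopoletin (7-hydroxy-6-methoxy-2H-chromen-2-one)
Product: 2 7-hydroxy-6-methoxy-2-oxo-2H-chromene-8-carbaldehyde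
Conditions: hexamethylenetetramine, CF3CO2H, 90 °C; then H2O, 60 °C
Reagents that add atoms: hexamethylenetetramine (C1N2CN3CN1CN(C2)C3); water (O)
Why: Duff ortho-formylation of a phenol; C8 is the only free position ortho or para to the 7-OH (C6 carries OMe, the para carbon is the ring fusion C4a), and hydrolysis of the benzylic iminium gives the aldehyde.

Step 2
Reactants: 2 7-hydroxy-6-methoxy-2-oxo-2H-chromene-8-carbaldehyde
Product: 3 6,7-dimethoxy-2-oxo-2H-chromene-8-carbaldehyde
Conditions: MeI, K2CO3, acetone, reflux
Reagents that add atoms: iodomethane (CI)
Why: Williamson O-methylation of the acidic, hydrogen-bonded phenol; carbonate in acetone should not open the lactone and the aldehyde has no α-hydrogen.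

Step 3
Reactants: 3 6,7-dimethoxy-2-oxo-2H-chromene-8-carbaldehyde; 4 1-bromo-2-methylprop-1-ene
Product: 7 (S)-8-(1-hydroxy-3-methylbut-2-en-1-yl)-6,7-dimethoxy-2H-chromen-2-one, via 2-methylprop-1-enyllithium 5 (not isolated), via bis(2-methylprop-1-enyl)zinc 6 (not isolated)
Conditions: 4, t-BuLi (2 equiv), Et2O, −78 °C; ZnBr2 (0.5 equiv), −78 to 0 °C; N,N,N′,N′-tetraethylethylenediamine, (2S)-(−)-3-exo-morpholinoisoborneol [(−)-MIB] (10 mol %), toluene, 0 °C, then 3; aq. NH4Cl
Reagents that add atoms: none
Why: Amino-alcohol-catalysed enantioselective addition of a dialkenylzinc to an aldehyde (ligand-accelerated, bimetallic zinc transition state); (−)-MIB should deliver the alkenyl group to the Si face of the formyl group, which gives (S)-7, the diamine holds back LiBr that would promote the racemic background reaction, and organozincs leave the lactone and the C3=C4 bond alone.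

Step 4
Reactants: 7 (S)-8-(1-hydroxy-3-methylbut-2-en-1-yl)-6,7-dimethoxy-2H-chromen-2-one; 8 3-methylbutanoic anhydride
Product: 9 (S)-1-(6,7-dimethoxy-2-oxo-2H-chromen-8-yl)-3-methylbut-2-en-1-yl 3-methylbutanoate
Conditions: Et3N, 4-(dimethylamino)pyridine (10 mol %), CH2Cl2, 0 °C to rt
Reagents that add atoms: none
Why: Acylation of a secondary alcohol under nucleophilic catalysis by 4-(dimethylamino)pyridine; the C1'–O bond is not broken, so the configuration is kept, and the basic medium avoids ionisation of the benzylic and allylic carbinol.

Step 5
Reactants: 9 (S)-1-(6,7-dimethoxy-2-oxo-2H-chromen-8-yl)-3-methylbut-2-en-1-yl 3-methylbutanoate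
Product: 12 (1R)-1-(6,7-dimethoxy-2-oxo-2H-chromen-8-yl)-3-methyl-2-oxobut-3-en-1-yl 3-methylbutanoate (target), via allylic hydroperoxide 10 (not isolated), via allylic peracetate 11 (not isolated)
Conditions: O2, 5,10,15,20-tetraphenylporphyrin (1 mol %), visible light, CH2Cl2, 0 °C; then Ac2O, pyridine, 0 °C to rt
Reagents that add atoms: dioxygen (O=O)
Why: Sensitised singlet oxygen adds to the electron-rich trisubstituted C2'=C3' bond in a Schenck ene reaction (perepoxide-like transition state): oxygen bonds to C2', a hydrogen is taken from one of the two C3' methyl groups and the double bond moves to C3'=C4', giving 10 as a mixture of C2' epimers. Acetylation of the hydroperoxide gives 11, and pyridine removes the C2' hydrogen as the O–O bond breaks (Kornblum–DeLaMare-type dehydration), so both epimers converge on the one ketone 12. The closest known reaction type is the one-flask photooxygenation and acetic anhydride–pyridine conversion of alkenes into transposed enones, together with the ene reaction of 1-substituted 3-methylbut-2-enyl acetates, which places the hydroperoxide next to the acyloxy carbon. No ring is closed. The only stereocentre made, C2', is erased in the same flask; C1' is not a reacting centre and becomes enolisable only after the last bond change, in a medium whose strongest base is pyridine. The step needs regioselectivity (oxygen at C2' and not at C3'), and the substrate secures it: the single C1' hydrogen lies in the plane of the alkene to avoid A(1,3) strain with the cis methyl group and is deactivated by the geminal acyloxy group, so only methyl hydrogens are in reach, and either methyl gives the same product. Chemoselectivity should hold because the coumarin C3=C4 bond and the isopropenyl ketone of 12 are electron-poor and inert to singlet oxygen, and the porphyrin triplet lies too low to sensitise coumarin photodimerisation.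

## Compound list

1 | scopoletin (7-hydroxy-6-methoxy-2H-chromen-2-one) | Oc1cc2oc(=O)ccc2cc1OC | starting material
2 | 7-hydroxy-6-methoxy-2-oxo-2H-chromene-8-carbaldehyde | O=Cc1c(O)c(OC)cc2ccc(=O)oc12 | intermediate
3 | 6,7-dimethoxy-2-oxo-2H-chromene-8-carbaldehyde | O=Cc1c(OC)c(OC)cc2ccc(=O)oc12 | intermediate
4 | 1-bromo-2-methylprop-1-ene | CC(C)=CBr | starting material
5 | 2-methylprop-1-enyllithium | [Li]C=C(C)C | intermediate
6 | bis(2-methylprop-1-enyl)zinc | CC(C)=C[Zn]C=C(C)C | intermediate
7 | (S)-8-(1-hydroxy-3-methylbut-2-en-1-yl)-6,7-dimethoxy-2H-chromen-2-one | CC(C)=C[C@H](O)c1c(OC)c(OC)cc2ccc(=O)oc12 | intermediate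
8 | 3-methylbutanoic anhydride | CC(C)CC(=O)OC(=O)CC(C)C | starting material
9 | (S)-1-(6,7-dimethoxy-2-oxo-2H-chromen-8-yl)-3-methylbut-2-en-1-yl 3-methylbutanoate | CC(C)=C[C@H](OC(=O)CC(C)C)c1c(OC)c(OC)cc2ccc(=O)oc12 | intermediate
10 | (1R)-1-(6,7-dimethoxy-2-oxo-2H-chromen-8-yl)-2-hydroperoxy-3-methylbut-3-en-1-yl 3-methylbutanoate (both C2' epimers) | C=C(C)C(OO)[C@H](OC(=O)CC(C)C)c1c(OC)c(OC)cc2ccc(=O)oc12 | intermediate
11 | (1R)-2-(acetylperoxy)-1-(6,7-dimethoxy-2-oxo-2H-chromen-8-yl)-3-methylbut-3-en-1-yl 3-methylbutanoate (both C2' epimers) | C=C(C)C(OOC(C)=O)[C@H](OC(=O)CC(C)C)c1c(OC)c(OC)cc2ccc(=O)oc12 | intermediate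
12 | (1R)-1-(6,7-dimethoxy-2-oxo-2H-chromen-8-yl)-3-methyl-2-oxobut-3-en-1-yl 3-methylbutanoate | C=C(C)C(=O)[C@H](OC(=O)CC(C)C)c1c(OC)c(OC)cc2ccc(=O)oc12 | target

## Step count and risks

Total step count: 5. Longest linear sequence: 5 steps (1 → 2 → 3 → 7 → 9 → 12).

**Step 5 (key step).** The most likely failure is erosion of configuration at C1' after the C2' ketone has formed, through enolisation by pyridine and acetate. The doubly activated C1'–O bond may also ionise, or the hydroperoxide may react along other peroxide pathways before it is acetylated. The fallback avoids both singlet oxygen and base. It sets out from 9: Upjohn dihydroxylation of the C2'=C3' bond (OsO4 cat., N-methylmorpholine N-oxide, acetone/H2O) should give the diol F1 as C2' epimers. Oxidation of its secondary hydroxyl (Dess–Martin periodinane, NaHCO3, CH2Cl2) should give the α-hydroxy ketone F2. Dehydration of the tertiary carbinol with the Burgess reagent (methyl N-(triethylammoniosulfonyl)carbamate, benzene, 50 °C) can only run toward a methyl group and comes back to the route at 12.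

**Step 3.** Face selection may be poor, because the two ortho oxygen substituents of 3 can chelate zinc and the crowded formyl group may react through the uncatalysed pathway. The fallback sets out from 3 and replaces catalytic C–C bond formation by catalytic ketone reduction. Addition of commercial 2-methylprop-1-enylmagnesium bromide (THF, −78 °C) should give the racemic alcohol F3, and MnO2 (CH2Cl2) the aryl enone F4. Corey–Bakshi–Shibata reduction with (R)-1-methyl-3,3-diphenyltetrahydro-1H,3H-pyrrolo[1,2-c][1,3,2]oxazaborole and BH3·SMe2 (THF, −20 °C) should then return to the route at 7. The (R)-catalyst is chosen on the model in which the aryl group with two ortho substituents is the larger ketone substituent; the antipode would be used if the alkenyl group proves to act as the larger one.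

**Step 1.** Formylation may be slow and incomplete, because the 7-hydroxycoumarin is a vinylogous carboxylic acid and a weak nucleophile, and the iminium intermediates can condense further with the phenol. The fallback sets out from 1 and makes the C8–C bond through a halogen. Iodination (N-iodosuccinimide, MeCN) at the only free ortho position should give 7-hydroxy-8-iodo-6-methoxy-2H-chromen-2-one F5, and methylation (MeI, K2CO3, acetone) should give 8-iodo-6,7-dimethoxy-2H-chromen-2-one F6. Iodine–magnesium exchange (iPrMgCl·LiCl, THF, −40 °C) followed by DMF returns to the route at 3.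

## Further compounds

F1 | step 5 | (1R)-1-(6,7-dimethoxy-2-oxo-2H-chromen-8-yl)-2,3-dihydroxy-3-methylbutyl 3-methylbutanoate (both C2' epimers) | CC(C)(O)C(O)[C@H](OC(=O)CC(C)C)c1c(OC)c(OC)cc2ccc(=O)oc12
F2 | step 5 | (1R)-1-(6,7-dimethoxy-2-oxo-2H-chromen-8-yl)-3-hydroxy-3-methyl-2-oxobutyl 3-methylbutanoate | CC(C)(O)C(=O)[C@H](OC(=O)CC(C)C)c1c(OC)c(OC)cc2ccc(=O)oc12
F3 | step 3 | rac-8-(1-hydroxy-3-methylbut-2-en-1-yl)-6,7-dimethoxy-2H-chromen-2-one | CC(C)=CC(O)c1c(OC)c(OC)cc2ccc(=O)oc12
F4 | step 3 | 6,7-dimethoxy-8-(3-methylbut-2-enoyl)-2H-chromen-2-one | CC(C)=CC(=O)c1c(OC)c(OC)cc2ccc(=O)oc12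
F5 | step 1 | 7-hydroxy-8-iodo-6-methoxy-2H-chromen-2-one | Ic1c(O)c(OC)cc2ccc(=O)oc12
F6 | step 1 | 8-iodo-6,7-dimethoxy-2H-chromen-2-one | Ic1c(OC)c(OC)cc2ccc(=O)oc12
A1 | alternative 1 | (R)-8-(1-hydroxy-3-methyl-2-oxobut-3-en-1-yl)-6,7-dimethoxy-2H-chromen-2-one | C=C(C)C(=O)[C@H](O)c1c(OC)c(OC)cc2ccc(=O)oc12
A2 | alternative 1 | 6,7-dimethoxy-8-(3-methyl-2-oxobut-3-en-1-yl)-2H-chromen-2-one | C=C(C)C(=O)Cc1c(OC)c(OC)cc2ccc(=O)oc12
A3 | alternative 1 | 8-[(1Z)-2-(tert-butyldimethylsilyloxy)-3-methylbuta-1,3-dien-1-yl]-6,7-dimethoxy-2H-chromen-2-one | C=C(C)/C(O[Si](C)(C)C(C)(C)C)=C/c1c(OC)c(OC)cc2ccc(=O)oc12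
A4 | alternative 2 | (1Z)-1-(6,7-dimethoxy-2-oxo-2H-chromen-8-yl)-3-methylbuta-1,3-dien-2-yl 3-methylbutanoate | C=C(C)/C(OC(=O)CC(C)C)=C/c1c(OC)c(OC)cc2ccc(=O)oc12
A5 | alternative 2 | (2R,3S)-3-(6,7-dimethoxy-2-oxo-2H-chromen-8-yl)-2-(prop-1-en-2-yl)oxiran-2-yl 3-methylbutanoate | C=C(C)[C@]1(OC(=O)CC(C)C)O[C@H]1c1c(OC)c(OC)cc2ccc(=O)oc12
A6 | alternative 3 | 8-(1-diazo-3-methyl-2-oxobut-3-en-1-yl)-6,7-dimethoxy-2H-chromen-2-one | C=C(C)C(=O)C(=[N+]=[N-])c1c(OC)c(OC)cc2ccc(=O)oc12
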